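The pyranone ring is disconnected at C4–C4a and O1–C2. Without C2–C4 the A ring is 4,5,6-trimethoxyresorcinol, in which C4a is the only unsubstituted ring carbon and the two hydroxyl-bearing carbons (future C5 and C8a) are related by the mirror plane through C4a and C7. One solvent-free thermal condensation with an α-benzyloxy aroylacetate should therefore form both bonds and ring C with no A-ring regiochemistry to control, the unused hydroxyl becoming 5-OH. The keto ester supplies C2, C3 with its oxygen, C4 and ring B. The 3-OH and 3'-OH travel as benzyl ethers, removed together by a final hydrogenolysis.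

Key step: step 6

Assumption: the target has no stereocentre and is achiral, so no enantiocontrol is required; the only stereocentre on the route, the α-carbon of the keto ester, is racemic and becomes sp2 C3 in the key step.

Step 1
Reactants: 1 2,3,4-trimethoxybenzaldehyde
Product: 2 5-bromo-2,3,4-trimethoxybenzaldehyde
Conditions: NBS (1.05 equiv), MeCN, rt to 50 °C
Reagents that add atoms: N-bromosuccinimide, O=C1CCC(=O)N1Br
Why: Electrophilic aromatic bromination should go to C5, which is ortho to the 4-OMe, para to the 2-OMe and meta to the formyl group, whereas C6 is ortho to the deactivating aldehyde; brominating before the aldehyde becomes a phenol avoids substitution next to a free OH.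

Step 2
Reactants: 2 5-bromo-2,3,4-trimethoxybenzaldehyde
Product: 4 5-bromo-2,3,4-trimethoxyphenol, via aryl formate 3 (not isolated)
Conditions: mCPBA, CH2Cl2, 0 °C to reflux; aq NaHCO3 wash, concentrate; then K2CO3 (cat.), MeOH, rt
Reagents that add atoms: meta-chloroperoxybenzoic acid, OOC(=O)c1cccc(Cl)c1
Why: Baeyer–Villiger oxidation (Dakin-type) of a benzaldehyde carrying ortho and para methoxy groups should proceed by aryl migration to the formate, which is cleaved by mild methanolysis without touching the aryl bromide.

Step 3
Reactants: 4 5-bromo-2,3,4-trimethoxyphenol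
Product: 5 4,5,6-trimethoxybenzene-1,3-diol
Conditions: CuI (10 mol %), N,N'-bis(4-hydroxy-2,6-dimethylphenyl)oxalamide (10 mol %), KOH (4 equiv), degassed DMSO/H2O 4:1, 100 °C, Ar; then aq HCl
Reagents that add atoms: potassium hydroxide, [K+].[OH-]
Why: Copper-catalysed Ullmann-type hydroxylation of an aryl bromide tolerates a free phenoxide (as in the classical copper-mediated hydrolysis of bromophenols); excess hydroxide and water should suppress diaryl ether formation and exclusion of oxygen should protect the electron-rich diol.

Step 4
Reactants: 6 3-hydroxy-4,5-dimethoxybenzoic acid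
Product: 8 3-(benzyloxy)-4,5-dimethoxybenzoic acid, via benzyl ester 7 (not isolated)
Conditions: BnBr (2.3 equiv), K2CO3, DMF, 60 °C; then 2 M NaOH, MeOH, 70 °C; aq HCl
Reagents that add atoms: benzyl bromide, BrCc1ccccc1; sodium hydroxide, [Na+].[OH-]
Why: Williamson benzylation of phenoxide and carboxylate followed by saponification of only the benzyl ester should leave the aryl benzyl ether intact.

Step 5
Reactants: 8 3-(benzyloxy)-4,5-dimethoxybenzoic acid; 9 ethyl 2-(benzyloxy)acetate
Product: 12 ethyl 2-(benzyloxy)-3-[3-(benzyloxy)-4,5-dimethoxyphenyl]-3-oxopropanoate (racemic), via aroyl chloride 10 (not isolated), via lithium ester enolate 11 (not isolated)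
Conditions: 8, (COCl)2, DMF (cat.), CH2Cl2, rt, evaporate; separately 9 (2.1 equiv), LiHMDS (2.1 equiv), THF, −78 °C; add 10 in THF, −78 to −40 °C; aq NH4Cl
Reagents that add atoms: none
Why: Crossed Claisen acylation of a preformed lithium glycolate enolate by an aroyl chloride should give C-acylation at low temperature, the second equivalent of enolate taking up the acidic proton of the product and the non-nucleophilic HMDS not competing for the acid chloride; the new α-stereocentre forms racemic and is erased in step 6.

Step 6
Reactants: 5 4,5,6-trimethoxybenzene-1,3-diol; 12 ethyl 2-(benzyloxy)-3-[3-(benzyloxy)-4,5-dimethoxyphenyl]-3-oxopropanoate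
Product: 15 3-(benzyloxy)-2-[3-(benzyloxy)-4,5-dimethoxyphenyl]-5-hydroxy-6,7,8-trimethoxy-4H-chromen-4-one, via aroylketene 13 (not isolated), via 2-benzyloxy-1,3-diketone 14 (not isolated)
Conditions: neat melt, 12 (1.3 equiv), 240 °C (microwave or metal bath), Ar sweep to remove EtOH and H2O, 20–40 min
Reagents that add atoms: none
Why: On heating, the enol form of 12 should expel ethanol to give aroyl(benzyloxy)ketene 13, whose ketene carbon is attacked by the only unsubstituted carbon of 5 (activated by two ortho hydroxyls and a para methoxy group), forming C4–C4a and diketone 14, while any aryl ester from reversible O-acylation returns to 13 at this temperature. The hydroxyl beside the new acyl group then adds to the B-ring ketone in a 6-exo-trig closure (O1–C2) and loss of water gives the aromatic pyranone, the other hydroxyl remaining as the hydrogen-bonded 5-OH. This is the Mentzer pyrone synthesis (a thermal, Simonis-type chromone formation from phloroglucinol-type phenols and β-keto esters), known with α-alkoxy aroylacetates as a route to 3-alkoxyflavones. No stereocentre is created, and the racemic α-carbon of 12 becomes sp2 C3. Site selectivity needs no control, because 5 has a single C–H and its two hydroxyls are mirror-related, so closure through either one leads to the same product. Chromone over coumarin formation rests on the acid-free conditions, under which C-acylation by the ketene precedes any attack of the arene on the aryl ketone, and on the α-substituent, which disfavours the Pechmann mode.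

Step 7
Reactants: 15 3-(benzyloxy)-2-[3-(benzyloxy)-4,5-dimethoxyphenyl]-5-hydroxy-6,7,8-trimethoxy-4H-chromen-4-one
Product: 16 3-demethyldigicitrin, 3,5-dihydroxy-2-(3-hydroxy-4,5-dimethoxyphenyl)-6,7,8-trimethoxy-4H-chromen-4-one
Conditions: H2 (1 atm), 10 % Pd/C, EtOAc/MeOH 1:1, rt
Reagents that add atoms: none
Why: Catalytic hydrogenolysis should cleave both benzyl ethers (enol ether at C3 and aryl ether at C3') while the conjugated chromone C2=C3 bond and the methyl ethers stay inert at ambient pressure and temperature.

Compound list
1 | 2,3,4-trimethoxybenzaldehyde | COc1ccc(C=O)c(OC)c1OC | starting material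
2 | 5-bromo-2,3,4-trimethoxybenzaldehyde | COc1c(Br)cc(C=O)c(OC)c1OC | intermediate
3 | 5-bromo-2,3,4-trimethoxyphenyl formate | COc1c(Br)cc(OC=O)c(OC)c1OC | intermediate
4 | 5-bromo-2,3,4-trimethoxyphenol | COc1c(Br)cc(O)c(OC)c1OC | intermediate
5 | 4,5,6-trimethoxybenzene-1,3-diol | COc1c(O)cc(O)c(OC)c1OC | intermediate
6 | 3-hydroxy-4,5-dimethoxybenzoic acid | COc1cc(C(=O)O)cc(O)c1OC | starting material
7 | benzyl 3-(benzyloxy)-4,5-dimethoxybenzoate | COc1cc(C(=O)OCc2ccccc2)cc(OCc2ccccc2)c1OC | intermediate
8 | 3-(benzyloxy)-4,5-dimethoxybenzoic acid | COc1cc(C(=O)O)cc(OCc2ccccc2)c1OC | intermediate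
9 | ethyl 2-(benzyloxy)acetate | CCOC(=O)COCc1ccccc1 | starting material
10 | 3-(benzyloxy)-4,5-dimethoxybenzoyl chloride | COc1cc(C(Cl)=O)cc(OCc2ccccc2)c1OC | intermediate
11 | lithium enolate of ethyl 2-(benzyloxy)acetate (enolate geometry not defined) | [Li+].CCOC([O-])=COCc1ccccc1 | intermediate
12 | ethyl 2-(benzyloxy)-3-[3-(benzyloxy)-4,5-dimethoxyphenyl]-3-oxopropanoate (racemic) | CCOC(=O)C(OCc1ccccc1)C(=O)c1cc(OC)c(OC)c(OCc2ccccc2)c1 | intermediate
13 | [3-(benzyloxy)-4,5-dimethoxybenzoyl](benzyloxy)ketene | O=C=C(OCc1ccccc1)C(=O)c1cc(OC)c(OC)c(OCc2ccccc2)c1 | intermediate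
14 | 2-(benzyloxy)-1-[3-(benzyloxy)-4,5-dimethoxyphenyl]-3-(2,6-dihydroxy-3,4,5-trimethoxyphenyl)propane-1,3-dione (racemic) | COc1c(OC)c(O)c(C(=O)C(OCc2ccccc2)C(=O)c2cc(OC)c(OC)c(OCc3ccccc3)c2)c(O)c1OC | intermediate
15 | 3-(benzyloxy)-2-[3-(benzyloxy)-4,5-dimethoxyphenyl]-5-hydroxy-6,7,8-trimethoxy-4H-chromen-4-one | COc1cc(-c2oc3c(OC)c(OC)c(OC)c(O)c3c(=O)c2OCc2ccccc2)cc(OCc2ccccc2)c1OC | intermediate
16 | 3-demethyldigicitrin, 3,5-dihydroxy-2-(3-hydroxy-4,5-dimethoxyphenyl)-6,7,8-trimethoxy-4H-chromen-4-one (achiral) | COc1cc(-c2oc3c(OC)c(OC)c(OC)c(O)c3c(=O)c2O)cc(O)c1OC | target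

Total step count: 7. Longest linear sequence: 5 steps (steps 1, 2, 3, 6 and 7); the keto ester branch (steps 4 and 5) joins at step 6.

Steps most likely to fail

1. Step 6. Reversible O-acylation may be followed by ring closure in the coumarin sense, the benzyl ethers may be lost or migrate at the melt temperature, and the ketene may dimerise or the keto ester decompose before C-acylation. Fallback, setting out from 5: Houben–Hoesch acylation with benzyloxyacetonitrile (ZnCl2, HCl gas, Et2O, 0 °C; then hot water) at the same single free carbon should give 2-(benzyloxy)-1-(2,6-dihydroxy-3,4,5-trimethoxyphenyl)ethan-1-one F1. Its trilithium salt (LiHMDS, THF, −78 °C) should be C-aroylated in a Baker–Venkataraman-type manner by acid chloride 10 (made from 8 as in step 5) to give diketone 14, now isolated. Mild acid cyclodehydration (TsOH cat., toluene, 80 °C) should then give 15, where the route is rejoined.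

2. Step 3. Oxidative addition to the very electron-rich bromophenoxide may be slow, the product may couple with unreacted bromide to a diaryl ether, and the diol may be oxidised under hot basic conditions. Fallback, setting out from 4: O-benzylation (BnBr, K2CO3, DMF) should give 1-(benzyloxy)-5-bromo-2,3,4-trimethoxybenzene F2. Bromine–lithium exchange (n-BuLi, THF, −78 °C), trapping with B(OMe)3 and oxidation of the boronate (H2O2, NaOH) should give 5-(benzyloxy)-2,3,4-trimethoxyphenol F3. Hydrogenolysis (H2, Pd/C, EtOAc) should return the route to 5.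

3. Step 5. The enolate may be acylated on oxygen, the glycolate ester may self-condense, and the product enolate may be acylated a second time. Fallback, setting out from 8: activation with CDI and Masamune-type acylation of magnesium ethyl malonate (potassium ethyl malonate, MgCl2, Et3N, THF/MeCN; acidic work-up with decarboxylation) should give ethyl 3-[3-(benzyloxy)-4,5-dimethoxyphenyl]-3-oxopropanoate F4. Regitz diazo transfer (p-ABSA, Et3N, MeCN) should give ethyl 3-[3-(benzyloxy)-4,5-dimethoxyphenyl]-2-diazo-3-oxopropanoate F5. Rh2(OAc)4-catalysed O–H insertion into benzyl alcohol (CH2Cl2, rt to reflux) should deliver 12, where the route is rejoined.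

Further compounds
F1 | step 6 | 2-(benzyloxy)-1-(2,6-dihydroxy-3,4,5-trimethoxyphenyl)ethan-1-one | COc1c(OC)c(O)c(C(=O)COCc2ccccc2)c(O)c1OC
F2 | step 3 | 1-(benzyloxy)-5-bromo-2,3,4-trimethoxybenzene | COc1c(Br)cc(OCc2ccccc2)c(OC)c1OC
F3 | step 3 | 5-(benzyloxy)-2,3,4-trimethoxyphenol | COc1c(O)cc(OCc2ccccc2)c(OC)c1OC
F4 | step 5 | ethyl 3-[3-(benzyloxy)-4,5-dimethoxyphenyl]-3-oxopropanoate | CCOC(=O)CC(=O)c1cc(OC)c(OC)c(OCc2ccccc2)c1
F5 | step 5 | ethyl 3-[3-(benzyloxy)-4,5-dimethoxyphenyl]-2-diazo-3-oxopropanoate | CCOC(=O)C(=[N+]=[N-])C(=O)c1cc(OC)c(OC)c(OCc2ccccc2)c1
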